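## Structural features

The target is a cyclohexane in which every ring carbon carries oxygen. C1 is quaternary and bears the exocyclic C7 as a benzoyloxymethyl group, C1 and C6 share an oxirane oxygen (a cis-fused 7-oxabicyclo[4.1.0]heptane), C2 and C3 carry acetates, and C4 and C5 carry free hydroxyls. The six stereocentres are contiguous, (1S,2R,3S,4R,5R,6S). Calling α the face of the oxirane oxygen and β the face of C7, the oxygens sit O2 α, O3 β, O4 α, O5 β, so every neighbouring pair from C2 to C6 is trans while O2 is cis to the oxirane. The fragile elements are the trisubstituted oxirane (acid, nucleophiles) and three esters that lie next to free or latent hydroxyls and can migrate under base. The real difficulty is not the carbon skeleton, which has only C1–C7 outside the ring, but placing six oxygens in four different states with full stereocontrol around a quaternary centre. The feature exploited is that C1, with its oxygen and C7, lies para to the oxygenated C4: this is a 4-substituted phenol oxidised to a 4-hydroxycyclohexa-2,5-dienone, in which C2/C6 and C3/C5 are enantiotopic pairs. The cis relation of O1 and O2 is what a short O–B–O tether delivers when the C1 hydroxyl carries an oxygen nucleophile to C2, so one desymmetrising event fixes C1 and C2 and leaves an enone (C4=O, C5=C6) to relay C3 to C6.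

## Logic of the disconnections

17 back to 16. The O4–H bond is traced to an O4–Si bond. O4 has to stay masked while the oxirane is built and moved, because a free O4 would steer an oxidant to the α face and could itself attack the neighbouring oxirane. Nothing is gained in skeleton, but the last step touches no stereocentre. The forward step needs a fluoride source that neither opens the oxirane nor moves acetates.

16 back to 15. The C6–O1 bond of the oxirane is cut and C6 is rejoined to O5. O1 is present from the earliest stage, so the oxirane is best closed by this oxygen onto C6, and the oxygen needed at C5 and the leaving group at C6 are then the same atom of a C5–C6 oxirane. The trisubstituted oxirane at the quaternary carbon is thereby replaced by a disubstituted one that comes from an alkene. The forward step needs O1 anti to the C5–C6 oxirane, and the ring must close without the neighbouring esters ending up scrambled.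

15 back to 13 through 14. The acetyl–O2 bond is cut and O1 and O2 are tied again through boron. These B–O bonds are the ones formed in the key step, and the boron bridge is the only mask of O1/O2 that comes off without acid or base next to an oxirane. No separate protecting steps are needed for O1 and O2. The forward step needs a neutral exchange of boron to another diol and an acylation that takes secondary O2 and leaves tertiary O1.

13 back to 12. Both C–O bonds of the C5–C6 oxirane are cut, leaving the C5=C6 alkene and removing two stereocentres. The forward step needs oxygen transfer to the β face, anti to O1 and O4, by an oxidant that is not hydroxyl-directed and does not attack the aryl–boron bond.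

12 back to 10 through 11. The O4–Si bond and then the C4–H bond are cut, which returns the C4 ketone and removes one stereocentre. The forward steps need 1,2-reduction with hydride entering on the β face (O4 trans to O3) and a silyl group that is bulky and does not migrate.

10 back to 6 through 9, 8 and 7. The acetyl–O3 bond and the C3–O bond are cut. C3 is the only enolisable position of 6 because C1 is quaternary, so regiochemistry is not in question. The forward steps need enol ether formation without loss of O2 and oxidation on the face away from the boron ring. O3 is acylated before O4 exists, which differentiates the two.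

6 back to 4 and 5. The C2–O bond and both B–O bonds are cut. This removes the last two stereocentres and one ring and arrives at an achiral dienone. The forward step needs a catalyst that tells the enantiotopic enone arms apart. The benzoate of 4 is kept because it is a target group, needs no later adjustment and is inert to the conditions used.

4 back to 3. The C1–O bond is cut and the ring is rearomatised. The forward step needs an oxidant that activates the phenol and lets water add at the para carbon faster than the benzylic ester solvolyses.

3 back to 1 and 2. The ester C–O bond at C7 is cut. The forward step must esterify the benzylic hydroxyl in the presence of the free phenol without a protecting group and without base, since the product is a base-labile 4-hydroxybenzyl ester.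

## Other disconnections considered

Alternative 1: The carbocycle is cut at C1=C6 (after removing the oxirane) and traced to a seven-membered cyclic sulfone A2 in which sulfur bridges C1 and C6. A Ramberg–Bäcklund reaction (α-halogenation, 1,3-elimination, extrusion of the sulfur bridge) would contract A2 to the fully protected cyclohexene A3. The hexitol A1 supplies C2–C5, with inversion at two centres to reach the all-trans array.
- In favour: the four secondary stereocentres come from the chiral pool with no stereoselective step, which is more certain than the relay in the chosen plan.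
- In favour: the oxirane would be installed by hydroxyl-directed epoxidation of C1=C6 from the face of a free O2. This fits the target better than an oxirane transposition and avoids any alkoxide beside esters; on this point the alternative is the better plan.
- Against: the ether pattern of A3 pairs O2 with O5 and O3 with O4, whereas the target pairs O2 with O3 (acetates) and O4 with O5 (free). Extra protecting-group exchanges are needed.
- Against: benzyl ethers must be removed beside an alkene or an oxirane, C7 has to be attached by α-alkylation of the sulfone, and the sequence from A1 is long.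
- Comparison: the ring contraction is mechanistically robust and stereochemically innocent, equal to the chosen key step in reliability. In step count the chosen plan (eleven steps) should be clearly shorter.

Alternative 2: C1–O and C4–O are cut together. A sensitised photooxygenation ([4+2]) of the diene A4 across C1 and C4 would give the bicyclic peroxide A5.
- In favour: two C–O bonds and the quaternary centre form in one reagent-free step, and O1 and O4 arrive cis, as the target requires. The chosen plan needs two separate events for these oxygens, so here the alternative is better.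
- In favour: the peroxide bridge could be isomerised to two oxiranes, leaving only hydrolytic opening of the disubstituted one. That would be the shortest endgame of all plans.
- Against: A4 is a sensitive 1,3-diene with two stereocentres that can aromatise by elimination, and its absolute configuration must come from its own synthesis.
- Against: the facial sense of the cycloaddition rests on a balance between the C2 hydroxyl and the C3 silyl ether.
- Against: the later opening must pick C5 over C4 and the disubstituted over the trisubstituted oxirane, and none of this is assured.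
- Comparison: the alternative is mechanistically more economical after its key step. The chosen plan is stronger in where its chirality originates: one catalytic step on an achiral precursor made in two steps.

Alternative 3: The C1–C2 bond is cut. An intramolecular Morita–Baylis–Hillman reaction of the enoate aldehyde A7 (from the pentose A6) under a nucleophilic phosphine or tertiary amine would form C1–C2, close the ring and restore C1=C6, giving the cyclohexene ester A8.
- In favour: C3, C4 and C5 come from the pool.
- In favour: the protecting pattern of A8 (free O2, 4-methoxybenzyl on O3, benzyl on O4/O5) matches the target pairs; this equals the chosen plan in oxygen differentiation and is better than Alternative 1.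
- In favour: the free O2 beside C1=C6 again allows directed epoxidation on the correct face, which is better than the Payne step.
- Against: C2 is created in the aldol event under substrate control only, and A7 can epimerise at C3 or lose its β-alkoxy group under the catalyst.
- Against: the ester must be reduced and benzoylated, and the benzyl ethers must finally be hydrogenolysed (H2 over Pd/C) beside the oxirane.
- Comparison: certainty of absolute configuration is equal or better; step count should be higher (about fifteen from A6), and the new stereocentre of the key step is less securely controlled than the tether-enforced cis fusion of the chosen plan.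

Key step: step 3

Remarks on the chemistry before the steps:
- Ring atoms carry the locants of the target throughout (C1 quaternary, C7 exocyclic); α and β are the faces defined above.
- The boronate 6 must be (3aR,7aR) for its C1 and C2 to map onto (1S,2R) of 17. The descriptor at C1 changes along the route only because substituent priorities change.
- Assumption: the quinine-derived (8α,9S) aminothiourea is taken to select the enone arm that leads to (3aR,7aR)-6. If its sense is opposite, the quinidine-derived (9R) pseudoenantiomer is used with no other change.

## Route

Step 1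
Reactants: 1 4-hydroxybenzyl alcohol; 2 benzoic acid
Product: 3 4-hydroxybenzyl benzoate
Conditions: PPh3, DIAD, THF, 0 °C → rt
Reagents that add atoms: none
Why: Mitsunobu esterification; only the benzylic hydroxyl is turned into an oxyphosphonium leaving group, and the far more acidic carboxylic acid rather than the phenol acts as the pronucleophile, so the phenol should stay free. The neutral conditions suit a 4-hydroxybenzyl ester, which would fragment under base.

Step 2
Reactants: 3 4-hydroxybenzyl benzoate
Product: 4 (1-hydroxy-4-oxocyclohexa-2,5-dien-1-yl)methyl benzoate
Conditions: PhI(OAc)2, MeCN/H2O (3:1), 0 °C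
Reagents that add atoms: water, O
Why: Oxidative dearomatisation of a para-substituted phenol by a trivalent iodine reagent; the phenol is activated at oxygen and water adds to the para carbon, giving the p-quinol. The product has a mirror plane through C1 and C4, so no stereochemistry arises, and the acidic medium avoids base-induced loss of benzoate.

Step 3
Reactants: 4 (1-hydroxy-4-oxocyclohexa-2,5-dien-1-yl)methyl benzoate; 5 phenylboronic acid
Product: 6 [(3aR,7aR)-5-oxo-2-phenyl-3a,4,5,7a-tetrahydro-1,3,2-benzodioxaborol-7a-yl]methyl benzoate
Conditions: N-[3,5-bis(trifluoromethyl)phenyl]-N′-[(8α,9S)-6′-methoxycinchonan-9-yl]thiourea (10 mol %), 4 Å molecular sieves, toluene, rt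
Reagents that add atoms: none
Why: This is the known amine–thiourea catalysed oxa-Michael addition of boronic acid hemiesters to γ-hydroxy enones, used here to desymmetrise a p-quinol. The tertiary C1 hydroxyl of 4 condenses reversibly with 5 to a hemiester; the quinuclidine nitrogen of the catalyst engages the B–OH group and makes its oxygen nucleophilic, while the thiourea hydrogen-bonds to the dienone carbonyl. That oxygen adds to the β-carbon of one enone arm in a 5-exo-trig conjugate addition, which forms the C2–O bond and closes the 1,3,2-dioxaborolane, and the enolate is protonated at C3. The O–B–O tether can reach C2 only on the face that carries O1, so the ring fusion is necessarily cis and the configuration of C2 follows from that of C1. C1 becomes a stereocentre solely because one of the two enantiotopic arms (C2 versus C6) is chosen, and this choice rests on the chiral pocket of the cinchona scaffold around the bound substrate. The step needs enantiotopic-group selectivity and a single addition: the mirror plane of 4 excludes regio- and diastereomers, and once the ring is closed boron has no hydroxyl left, so the second arm stays an enone. Molecular sieves take up the water of condensation, and the uncatalysed addition should be slow because the hemiester oxygen is a poor nucleophile without the amine.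

Step 4
Reactants: 6 [(3aR,7aR)-5-oxo-2-phenyl-3a,4,5,7a-tetrahydro-1,3,2-benzodioxaborol-7a-yl]methyl benzoate
Product: 9 [(3aR,4R,7aR)-4-hydroxy-5-oxo-2-phenyl-3a,4,5,7a-tetrahydro-1,3,2-benzodioxaborol-7a-yl]methyl benzoate, via silyl dienol ether 7 (not isolated), via silyloxy oxirane 8 (not isolated)
Conditions: TMSOTf, Et3N, CH2Cl2, 0 °C; evaporate, pentane extract; DMDO, acetone/CH2Cl2, −78 → 0 °C; then citric acid, THF/H2O, 0 °C
Reagents that add atoms: dimethyldioxirane (DMDO), CC1(C)OO1; trimethylsilyl triflate, C[Si](C)(C)OS(=O)(=O)C(F)(F)F (its silyl group stays only in 7 and 8)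
Why: Rubottom oxidation; enolisation can only go toward C3 because C1 is quaternary, and the electrophilic dioxirane should attack the electron-rich enol ether on the β face, away from the cis-fused dioxaborolane at C2, so that O3 ends trans to O2. A dioxirane rather than a peracid is chosen because it should leave the aryl–boron bond untouched.

Step 5
Reactants: 9 [(3aR,4R,7aR)-4-hydroxy-5-oxo-2-phenyl-3a,4,5,7a-tetrahydro-1,3,2-benzodioxaborol-7a-yl]methyl benzoate
Product: 10 [(3aR,4R,7aR)-4-acetoxy-5-oxo-2-phenyl-3a,4,5,7a-tetrahydro-1,3,2-benzodioxaborol-7a-yl]methyl benzoate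
Conditions: Ac2O, pyridine, DMAP (cat.), CH2Cl2, 0 °C
Reagents that add atoms: acetic anhydride, CC(=O)OC(C)=O
Why: Acylation of the secondary α-hydroxyl under nucleophilic catalysis; acetylating O3 before O4 exists differentiates the two oxygens without a further protecting group. Low temperature and short exposure to base limit epimerisation at C3 and elimination of O2.

Step 6
Reactants: 10 [(3aR,4R,7aR)-4-acetoxy-5-oxo-2-phenyl-3a,4,5,7a-tetrahydro-1,3,2-benzodioxaborol-7a-yl]methyl benzoate
Product: 11 [(3aR,4S,5R,7aR)-4-acetoxy-5-hydroxy-2-phenyl-3a,4,5,7a-tetrahydro-1,3,2-benzodioxaborol-7a-yl]methyl benzoate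
Conditions: NaBH4, CeCl3·7H2O, MeOH/THF, −78 °C
Reagents that add atoms: none
Why: Luche reduction, 1,2-selective for the enone carbonyl and unreactive toward the esters at −78 °C. In the half-chair with O2 and the O3 acetate equatorial, the axial hydrogen at C3 points to the α face, so axial hydride delivery comes from the β face and places O4 on the α face, trans to O3.

Step 7
Reactants: 11 [(3aR,4S,5R,7aR)-4-acetoxy-5-hydroxy-2-phenyl-3a,4,5,7a-tetrahydro-1,3,2-benzodioxaborol-7a-yl]methyl benzoate
Product: 12 [(3aR,4R,5R,7aR)-4-acetoxy-2-phenyl-5-(triisopropylsilyloxy)-3a,4,5,7a-tetrahydro-1,3,2-benzodioxaborol-7a-yl]methyl benzoate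
Conditions: TIPSOTf, 2,6-lutidine, CH2Cl2, −78 → 0 °C
Reagents that add atoms: triisopropylsilyl triflate, CC(C)[Si](C(C)C)(C(C)C)OS(=O)(=O)C(F)(F)F
Why: Silylation of the allylic hydroxyl with a silyl triflate and a hindered base, which does not move the neighbouring acetate. The triisopropylsilyl group removes the hydroxyl that would direct an oxidant to the α face, adds bulk on that face, and resists 1,2-migration under the basic conditions of step 10.

Step 8
Reactants: 12 [(3aR,4R,5R,7aR)-4-acetoxy-2-phenyl-5-(triisopropylsilyloxy)-3a,4,5,7a-tetrahydro-1,3,2-benzodioxaborol-7a-yl]methyl benzoate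
Product: 13 5,6-β-oxirane of 12 (target locants 1R,2R,3R,4R,5S,6R; boronate on O1/O2, acetate on O3, silyl ether on O4)
Conditions: DMDO (excess), acetone/CH2Cl2, 0 °C → rt
Reagents that add atoms: dimethyldioxirane (DMDO), CC1(C)OO1
Why: Dioxirane epoxidation of an alkene with no free hydroxyl to direct it. In the preferred half-chair (O2, O3 and O4 equatorial) the C1–O1 bond is pseudoaxial on the α face and, with the dioxaborolane ring and the silyl ether, shields that face, whereas C7 is pseudoequatorial, so oxygen should be delivered to the β face. The neutral, electrophilic oxidant should tolerate the boronate and the esters.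

Step 9
Reactants: 13 5,6-β-oxirane of 12
Product: 15 [(1R,2S,3R,4R,5R,6S)-3,4-diacetoxy-2-hydroxy-5-(triisopropylsilyloxy)-7-oxabicyclo[4.1.0]heptan-2-yl]methyl benzoate, via epoxy diol 14 (not isolated)
Conditions: pinacol, CH2Cl2, rt; then Ac2O, pyridine, DMAP (cat.), 0 °C
Reagents that add atoms: acetic anhydride, CC(=O)OC(C)=O
Why: Transesterification of the boronate to the more stable pinacol ester frees O1 and O2 under neutral conditions that leave the oxirane and esters alone. Acetylation then takes the secondary O2 and not the tertiary O1, just as it leaves the tertiary hydroxyls of excess pinacol.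

Step 10
Reactants: 15 [(1R,2S,3R,4R,5R,6S)-3,4-diacetoxy-2-hydroxy-5-(triisopropylsilyloxy)-7-oxabicyclo[4.1.0]heptan-2-yl]methyl benzoate
Product: 16 [(1S,2R,3R,4R,5S,6S)-2,3-diacetoxy-5-hydroxy-4-(triisopropylsilyloxy)-7-oxabicyclo[4.1.0]heptan-1-yl]methyl benzoate
Conditions: KN(SiMe3)2 (1.05 equiv), THF, −78 → −20 °C; AcOH, −78 °C
Reagents that add atoms: none
Why: Payne rearrangement; the O1 alkoxide, antiperiplanar to the C6–O bond of the β-oxirane, attacks C6 from the α face in a 3-exo-tet closure with inversion at C6 and releases O5 as the β-alkoxide. The equilibrium should favour the trisubstituted oxirane and the secondary alkoxide. Acetyl transfer from O2 to O1 is reversible and returns through the tertiary alkoxide, the only species that can close the ring, and the cold acidic quench protonates O5 before it can take an acyl group.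

Step 11
Reactants: 16 [(1S,2R,3R,4R,5S,6S)-2,3-diacetoxy-5-hydroxy-4-(triisopropylsilyloxy)-7-oxabicyclo[4.1.0]heptan-1-yl]methyl benzoate
Product: 17 [(1S,2R,3S,4R,5R,6S)-2,3-diacetoxy-4,5-dihydroxy-7-oxabicyclo[4.1.0]heptan-1-yl]methyl benzoate
Conditions: HF·pyridine, pyridine, THF, 0 °C → rt
Reagents that add atoms: none
Why: Fluoride cleavage of the Si–O bond in a buffered, weakly acidic medium, which should neither open the oxirane nor promote acetyl migration to the freed O4. No stereocentre is touched.

## Compound list

1 | 4-hydroxybenzyl alcohol | OCc1ccc(O)cc1 | starting material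
2 | benzoic acid | OC(=O)c1ccccc1 | starting material
3 | 4-hydroxybenzyl benzoate | O=C(OCc1ccc(O)cc1)c1ccccc1 | intermediate
4 | (1-hydroxy-4-oxocyclohexa-2,5-dien-1-yl)methyl benzoate, i.e. 4-(benzoyloxymethyl)-4-hydroxycyclohexa-2,5-dien-1-one | O=C1C=CC(O)(COC(=O)c2ccccc2)C=C1 | intermediate
5 | phenylboronic acid | OB(O)c1ccccc1 | starting material
6 | [(3aR,7aR)-5-oxo-2-phenyl-3a,4,5,7a-tetrahydro-1,3,2-benzodioxaborol-7a-yl]methyl benzoate (cis-fused phenylboronate of the C1,C2-diol enone) | O1B(c2ccccc2)O[C@@H]2CC(=O)C=C[C@]12COC(=O)c1ccccc1 | intermediate
7 | [(3aR,7aR)-2-phenyl-5-(trimethylsilyloxy)-3a,7a-dihydro-1,3,2-benzodioxaborol-7a-yl]methyl benzoate (silyl dienol ether, not isolated) | O1B(c2ccccc2)O[C@@H]2C=C(O[Si](C)(C)C)C=C[C@]12COC(=O)c1ccccc1 | intermediate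
8 | 3,4-β-oxirane of 7 carrying OSiMe3 on C4 (target locants 1R,2R,3R,4R; not isolated) | O1B(c2ccccc2)O[C@@H]2[C@H]3O[C@@]3(O[Si](C)(C)C)C=C[C@]12COC(=O)c1ccccc1 | intermediate
9 | [(3aR,4R,7aR)-4-hydroxy-5-oxo-2-phenyl-3a,4,5,7a-tetrahydro-1,3,2-benzodioxaborol-7a-yl]methyl benzoate | O1B(c2ccccc2)O[C@@H]2[C@@H](O)C(=O)C=C[C@]12COC(=O)c1ccccc1 | intermediate
10 | [(3aR,4R,7aR)-4-acetoxy-5-oxo-2-phenyl-3a,4,5,7a-tetrahydro-1,3,2-benzodioxaborol-7a-yl]methyl benzoate | O1B(c2ccccc2)O[C@@H]2[C@@H](OC(C)=O)C(=O)C=C[C@]12COC(=O)c1ccccc1 | intermediate
11 | [(3aR,4S,5R,7aR)-4-acetoxy-5-hydroxy-2-phenyl-3a,4,5,7a-tetrahydro-1,3,2-benzodioxaborol-7a-yl]methyl benzoate | O1B(c2ccccc2)O[C@@H]2[C@@H](OC(C)=O)[C@H](O)C=C[C@]12COC(=O)c1ccccc1 | intermediate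
12 | [(3aR,4R,5R,7aR)-4-acetoxy-2-phenyl-5-(triisopropylsilyloxy)-3a,4,5,7a-tetrahydro-1,3,2-benzodioxaborol-7a-yl]methyl benzoate | O1B(c2ccccc2)O[C@@H]2[C@@H](OC(C)=O)[C@H](O[Si](C(C)C)(C(C)C)C(C)C)C=C[C@]12COC(=O)c1ccccc1 | intermediate
13 | 5,6-β-oxirane of 12 (target locants 1R,2R,3R,4R,5S,6R) | O1B(c2ccccc2)O[C@@H]2[C@@H](OC(C)=O)[C@H](O[Si](C(C)C)(C(C)C)C(C)C)[C@H]3O[C@H]3[C@]12COC(=O)c1ccccc1 | intermediate
14 | [(1R,2R,3R,4R,5R,6S)-4-acetoxy-2,3-dihydroxy-5-(triisopropylsilyloxy)-7-oxabicyclo[4.1.0]heptan-2-yl]methyl benzoate (epoxy diol, not isolated) | CC(=O)O[C@H]1[C@H](O[Si](C(C)C)(C(C)C)C(C)C)[C@H]2O[C@H]2[C@@](O)(COC(=O)c2ccccc2)[C@@H]1O | intermediate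
15 | [(1R,2S,3R,4R,5R,6S)-3,4-diacetoxy-2-hydroxy-5-(triisopropylsilyloxy)-7-oxabicyclo[4.1.0]heptan-2-yl]methyl benzoate | CC(=O)O[C@H]1[C@H](O[Si](C(C)C)(C(C)C)C(C)C)[C@H]2O[C@H]2[C@@](O)(COC(=O)c2ccccc2)[C@@H]1OC(C)=O | intermediate
16 | [(1S,2R,3R,4R,5S,6S)-2,3-diacetoxy-5-hydroxy-4-(triisopropylsilyloxy)-7-oxabicyclo[4.1.0]heptan-1-yl]methyl benzoate | CC(=O)O[C@H]1[C@H](O[Si](C(C)C)(C(C)C)C(C)C)[C@@H](O)[C@@H]2O[C@]2(COC(=O)c2ccccc2)[C@@H]1OC(C)=O | intermediate
17 | [(1S,2R,3S,4R,5R,6S)-2,3-diacetoxy-4,5-dihydroxy-7-oxabicyclo[4.1.0]heptan-1-yl]methyl benzoate | CC(=O)O[C@H]1[C@H](O)[C@@H](O)[C@@H]2O[C@]2(COC(=O)c2ccccc2)[C@@H]1OC(C)=O | target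

## Step count and least certain steps

Total: 11 steps. Longest linear sequence: 11 steps (1 to 17); 2 and 5 are used as purchased.

Step 3 (key step). The most likely failure is incomplete discrimination between the two enone arms, or erosion of enantiomeric purity by reversible ring opening (retro-oxa-Michael) over long reaction times. Hemiester formation at the hindered tertiary hydroxyl may also be slow. The fallback changes tether and activation mode and sets out from 4. An acetalisation/oxa-Michael cascade with cyclohexanecarbaldehyde under a BINOL-derived chiral phosphoric acid closes the same C2–O bond through a hemiacetal oxygen and should give the cis-fused 2-cyclohexyl-1,3-dioxolane enone F1. Hydrolysis of the acetal in aqueous acetic acid gives the diol enone F2, which is condensed with 5 (MgSO4, CH2Cl2) and comes back to the route at 6.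

Step 10. The most likely failure is transfer of the acetyl group from O2 to the O1 alkoxide and onward scrambling of acetyl and benzoyl groups running ahead of oxirane closure, or 1,3-transfer of the O3 acetyl to the new O5 alkoxide. Acyl transfer to a neighbouring alkoxide is intrinsically faster than a 3-exo-tet opening. The fallback keeps the rearrangement but removes the cis acyl neighbour and traps O5, setting out from 14, which is then isolated after the pinacol exchange. 4-Methoxybenzyl trichloroacetimidate with catalytic La(OTf)3 in toluene etherifies the secondary O2 to give the 2-O-(4-methoxybenzyl) epoxy alcohol F3. KN(SiMe3)2 followed by Et3SiCl effects the Payne shift and caps O5 in the same flask, giving the rearranged 5-O-triethylsilyl oxirane F4. DDQ in wet CH2Cl2 frees O2 to give the alcohol F5, Ac2O/pyridine/DMAP gives the 2,3-diacetate bis-silyl ether F6, and HF·pyridine removes both silyl groups, coming back to the route at 17.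

Step 8. The most likely failure is oxygen transfer to the α face, because the benzoyloxymethyl group on C1 hinders the β face more than the conformational argument allows, together with slow reaction of an alkene flanked by two allylic oxygens. The fallback inverts the facial outcome by a two-stage ionic route and sets out from 12. NBS in aqueous DME places bromonium on whichever face an electrophile prefers and water enters anti, expected at C5 (the carbon remote from the quaternary centre), to give the 6α-bromo-5β-hydroxy compound F7. K2CO3 in MeCN then closes the oxirane by displacement of bromide, which puts the oxygen on the β face and comes back to the route at 13. Either regioisomeric bromohydrin would converge on the same oxirane.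

Step 4. The most likely failure is expulsion of the β-oxygen O2 (retro-oxa-Michael) during enolisation, or attack of the oxidant on the α face. The fallback avoids an enol ether altogether and sets out from 6: α′-acetoxylation of the enone with Mn(OAc)3·2H2O in refluxing benzene (a trivalent manganese enolate transfers acetate to C3, trans to the C2 substituent) should give the acetate directly and comes back to the route at 10, with no new compound on the way.

Step 6. The most likely failure is hydride delivery from the α face, giving the C4 epimer, or acetyl migration from O3 to the new O4 alkoxide; brief methanolysis of the boronate is a lesser concern. The fallback replaces conformational control by intramolecular delivery and changes the order of protection, setting out from 9. Me4NBH(OAc)3 in MeCN/AcOH at −20 °C binds the free O3 hydroxyl and delivers hydride on its own face, which should give the trans-3,4-diol F8. One equivalent of TIPSOTf with 2,6-lutidine at −78 °C silylates the less hindered allylic O4 to give the 4-O-silyl 3-alcohol F9, and Ac2O/pyridine/DMAP acetylates O3, coming back to the route at 12.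

## Further compounds

F1 | step 3 | [(3aR,7aR)-2-cyclohexyl-5-oxo-3a,4,5,7a-tetrahydro-1,3-benzodioxol-7a-yl]methyl benzoate (acetal carbon as formed) | O1C(C2CCCCC2)O[C@@H]2CC(=O)C=C[C@]12COC(=O)c1ccccc1
F2 | step 3 | [(1R,6R)-1,6-dihydroxy-4-oxocyclohex-2-en-1-yl]methyl benzoate | O[C@@H]1CC(=O)C=C[C@@]1(O)COC(=O)c1ccccc1
F3 | step 10 | 2-O-(4-methoxybenzyl) ether of 14 (5,6-β-oxirane, free O1 hydroxyl, O3 acetate, O4 triisopropylsilyl ether) | CC(=O)O[C@H]1[C@H](O[Si](C(C)C)(C(C)C)C(C)C)[C@H]2O[C@H]2[C@@](O)(COC(=O)c2ccccc2)[C@@H]1OCc1ccc(OC)cc1
F4 | step 10 | 1,6-α-oxirane with O2 4-methoxybenzyl ether, O3 acetate, O4 triisopropylsilyl ether and O5 triethylsilyl ether | CC(=O)O[C@H]1[C@H](O[Si](C(C)C)(C(C)C)C(C)C)[C@@H](O[Si](CC)(CC)CC)[C@@H]2O[C@]2(COC(=O)c2ccccc2)[C@@H]1OCc1ccc(OC)cc1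
F5 | step 10 | 1,6-α-oxirane with free O2 hydroxyl, O3 acetate, O4 triisopropylsilyl ether and O5 triethylsilyl ether | CC(=O)O[C@H]1[C@H](O[Si](C(C)C)(C(C)C)C(C)C)[C@@H](O[Si](CC)(CC)CC)[C@@H]2O[C@]2(COC(=O)c2ccccc2)[C@@H]1O
F6 | step 10 | 1,6-α-oxirane 2,3-diacetate with O4 triisopropylsilyl ether and O5 triethylsilyl ether | CC(=O)O[C@H]1[C@H](O[Si](C(C)C)(C(C)C)C(C)C)[C@@H](O[Si](CC)(CC)CC)[C@@H]2O[C@]2(COC(=O)c2ccccc2)[C@@H]1OC(C)=O
F7 | step 8 | 6α-bromo-5β-hydroxy adduct of 12 (boronate, O3 acetate and O4 silyl ether retained) | O1B(c2ccccc2)O[C@@H]2[C@@H](OC(C)=O)[C@H](O[Si](C(C)C)(C(C)C)C(C)C)[C@@H](O)[C@H](Br)[C@]12COC(=O)c1ccccc1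
F0 | step 4 | none | none
F8 | step 6 | cis-fused phenylboronate with 3β,4α-diol and C5=C6 alkene (target locants) | O1B(c2ccccc2)O[C@@H]2[C@@H](O)[C@H](O)C=C[C@]12COC(=O)c1ccccc1
F9 | step 6 | 4-O-triisopropylsilyl ether of F8 with free 3β-hydroxyl | O1B(c2ccccc2)O[C@@H]2[C@@H](O)[C@H](O[Si](C(C)C)(C(C)C)C(C)C)C=C[C@]12COC(=O)c1ccccc1
A1 | alternative 1 | D-mannitol | OC[C@@H](O)[C@@H](O)[C@H](O)[C@H](O)CO
A2 | alternative 1 | thiepane 1,1-dioxide with CH2O(4-methoxybenzyl) on one α-carbon (either epimer there), 4-methoxybenzyl ethers on O2/O5 and benzyl ethers on O3/O4 | COc1ccc(COCC2S(=O)(=O)C[C@H](OCc3ccc(OC)cc3)[C@@H](OCc3ccccc3)[C@H](OCc3ccccc3)[C@H]2OCc2ccc(OC)cc2)cc1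
A3 | alternative 1 | fully protected C7-branched all-trans cyclohexenetetrol with C1=C6 | COc1ccc(COCC2=C[C@H](OCc3ccc(OC)cc3)[C@@H](OCc3ccccc3)[C@H](OCc3ccccc3)[C@H]2OCc2ccc(OC)cc2)cc1
A4 | alternative 2 | cyclohexa-1,3-diene with CH2OBz on C1, hydroxyl on C2 and tert-butyldimethylsilyl ether on C3 | O=C(OCC1=CC=C[C@H](O[Si](C)(C)C(C)(C)C)[C@H]1O)c1ccccc1
A5 | alternative 2 | C1,C4-endoperoxide with C2 hydroxyl, C3 silyl ether and C7 benzoate | O1O[C@]2(COC(=O)c3ccccc3)[C@H](O)[C@@H](O[Si](C)(C)C(C)(C)C)[C@H]1C=C2
A6 | alternative 3 | D-xylose (open-chain form) | O=C[C@H](O)[C@@H](O)[C@H](O)CO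
A7 | alternative 3 | ethyl (E)-4,5-bis(benzyloxy)-6-(4-methoxybenzyloxy)-7-oxohept-2-enoate (D-xylo configuration) | CCOC(=O)/C=C/[C@H](OCc1ccccc1)[C@@H](OCc1ccccc1)[C@H](OCc1ccc(OC)cc1)C=O
A8 | alternative 3 | ethyl cyclohexene-1-carboxylate with C2 hydroxyl, C3 4-methoxybenzyl ether and C4/C5 benzyl ethers | CCOC(=O)C1=C[C@H](OCc2ccccc2)[C@@H](OCc2ccccc2)[C@H](OCc2ccc(OC)cc2)[C@H]1O
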